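Your closed, stirred flask holds one charge of starting material, and partner is the setting you change.

in all of them: starting material 0.019 M

| flask | partner | remark | time |
|---|---|---|---|
| larch | 0.011 M | run made earlier |  |
| maple | 0.027 M | run made earlier |  |
| ash | 0.086 M | run made earlier |  |
| north-west | 0.0100 M |  | 80 min |
| south | 0.0200 M |  | 80 min |
| north-east | 0.0400 M |  | 80 min |
| east | 0.0800 M |  | 80 min |

| run | time / min | product / % | starting material / % |
|---|---|---|---|
| larch | 6.00 | 0 | 96.3 |
| larch | 12.0 | 0.9 | 91.6 |
| larch | 25.0 | 1.0 | 82.4 |
| larch | 40.0 | 2.9 | 74.6 |
| larch | 80.0 | 10.5 | 57.8 |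
| maple | 15.0 | 0.3 | 82.7 |
| maple | 30.0 | 2.2 | 68.8 |
| maple | 50.0 | 5.6 | 54.7 |
| maple | 60.0 | 7.1 | 48.5 |
| maple | 80.0 | 9.5 | 40.5 |
| ash | 6.00 | 1.3 | 81.5 |
| ash | 12.0 | 0.7 | 66.1 |
| ash | 25.0 | 0.9 | 44.9 |
| ash | 40.0 | 2.7 | 29.4 |
| ash | 80.0 | 6.9 | 11.6 |

(readings scatter by 0.5 percentage points)

- a reading or a percentage of product counts all its forms, free or not
- "hardly changes" means that all values lie within two and a half points (for a concentration: within two and a half percent of the largest)
- a reading of starting material is of its free form alone

* amount of product at the end, in percent of the starting material charged for north-west, south, north-east, east, in this order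
* the shape of the row from first to last (falls, then rises / hardly changes / rises, then falls / rises all the way / falls all the way)

Work with the fraction left, not the fraction made. The last reading of a run gives two quantities, the second being the minutes an average charged molecule stood free, if the loss were exponential:

loss constant = ln(1 / fraction left) / time

free time = (1 − fraction left) / loss constant

The larch run gives a loss constant of 0.00685 min⁻¹ and a free time of 61.6 min. The ash run gives 0.0269 min⁻¹ and 32.8 min. The maple run gives 0.0113 min⁻¹ and 52.7 min.

Now divide product by free time. I call this the product rate per free minute 0.00170 min⁻¹, the value for larch. Ash reads 0.00210 min⁻¹, and maple reads 0.00180 min⁻¹, which lies between them. Product as a share of starting material lost moves by a larger factor, falling from 24.9% in larch to 7.81% in ash. So I reckon with free time.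

The loose ceiling is the starting material lost, and the floor is zero. Interpolating the loss constant in partner, and going slightly below larch for north-west, I get these fractions left:

north-west: 0.00657 min⁻¹, left 59.1%, free time 62.2 min

east: 0.0253 min⁻¹, left 13.2%, free time 34.3 min

Multiplying by the larch and ash product rates tightens the bracket to 10.6% to 13.1% for north-west and 5.84% to 7.20% for east. This tighter bracket assumes that the product rate stays between its larch and ash readings, so it is an estimate and not a strict bound. The estimated east ceiling stands below the estimated north-west floor, and free time shortens from larch through maple to ash, so I expect a falling row.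

The forecast gives 10.6%, 10%, 9% and 7.2%, shape falls all the way, as it chose to “interpolate the 80-min yields smoothly”, which puts north-west on my floor and east on my ceiling.

The flasks give 10.9%, 10.0%, 8.57% and 6.44%, shape falls all the way.

    starting material + product ⇌ idle adduct, settled at all times (K = 41.0 L mol⁻¹)
    starting material + partner ⇌ intermediate B (K = 230 L mol⁻¹, k = 22.0 L mol⁻¹ h⁻¹)
    intermediate A → product (k = 1.10 h⁻¹)
    starting material → intermediate A (k = 0.210 h⁻¹)

At 80.0 min, intermediate B holds 75.6% of the charge in east, against 17.2% in north-west. South ended with 46.7% of its starting material free, so its loss constant is 0.00952 min⁻¹ and its free time 56.0 min. The larch and ash product rates then bracket south at 9.52% to 11.8%, and south holds 10.0% of product.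

The data are calculated for substances that don't exist, and the scatter is random.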